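**Retrosynthetic overview**
- Kuraridin ⇐ global MOM removal ⇐ aryl–acyl bond: an ortho-lithiated (R)-lavandulyl arene adds to a B-ring cinnamoyl Weinreb amide (no aldol).
- Lavandulyl isopropenyl ⇐ methylenation of a methyl ketone ⇐ ring-opened (3R)-3-prenyl-dihydrocoumarin.
- Key disconnection: the dihydrocoumarin ⇐ formal [4+2] of a dearomatized o-quinone methide (from a mirror-symmetric bis-Boc 2,6-dihydroxy-4-methoxybenzyl alcohol) with a chiral NHC-bound enolate of 5-methylhex-4-enoic acid. This sets the only stereocentre and differentiates the two equivalent phenol oxygens.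
- Rings: both benzene rings are bought. The only ring formed is the temporary δ-lactone (step 4), which is opened again in step 5.

**Assumptions**
- 5-Methylhex-4-enoic acid (5) and phosphonate 12 are catalogue items.
- The (5aS,10bR) antipode of the aminoindanol-derived N-mesityl triazolium salt is assumed to give 3R. This must be confirmed on the first run (chiral HPLC, then rotation of 15 against natural kuraridin); the antipodal salt is equally available if the sense is reversed.
- One-pot, two-stage operations are counted as one step.

**Route**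

Step 1
Reactants: 1, 2,4,6-trihydroxybenzaldehyde
Product: 2, 2,6-dihydroxy-4-methoxybenzaldehyde
Conditions: MeI (1.05 equiv), Li2CO3 (1.1 equiv), DMF, 40 °C; minor 2-O-methyl and di-O-methyl products removed by chromatography/crystallisation
Reagents that add atoms: iodomethane, CI
Why: the 4-OH (para to CHO, most acidic, least hindered) is alkylated first under weak base with limiting MeI (Williamson etherification), and the product keeps the mirror symmetry used later.

Step 2
Reactants: 2, 2,6-dihydroxy-4-methoxybenzaldehyde
Product: 3, 2,6-bis[(tert-butoxycarbonyl)oxy]-4-methoxybenzaldehyde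
Conditions: Boc2O (2.4 equiv), i-Pr2NEt (2.5 equiv), DMAP (5 mol %), THF, 0 °C → rt
Reagents that add atoms: di-tert-butyl dicarbonate, CC(C)(C)OC(=O)OC(=O)OC(C)(C)C
Why: DMAP-catalysed O-acylation converts both phenols into aryl tert-butyl carbonates, which mask them now and can later be transferred to a neighbouring benzylic alkoxide.

Step 3
Reactants: 3, 2,6-bis(Boc-oxy)-4-methoxybenzaldehyde
Product: 4, {2,6-bis[(tert-butoxycarbonyl)oxy]-4-methoxyphenyl}methanol
Conditions: BH3·THF (1.1 equiv), THF, −10 → 0 °C; MeOH quench, neutral work-up, used at once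
Reagents that add atoms: none
Why: neutral borane reduction gives an alkoxyborane and not a free alkoxide, so the aryl carbonates neither migrate nor eliminate and the symmetric benzylic alcohol is obtained intact.

Step 4 (key step)
Reactants: 4, {2,6-bis(Boc-oxy)-4-methoxyphenyl}methanol; 5, 5-methylhex-4-enoic acid
Product: 6, (3R)-5-[(tert-butoxycarbonyl)oxy]-7-methoxy-3-(3-methylbut-2-en-1-yl)-3,4-dihydro-2H-chromen-2-one
Conditions: 5 (1.8 equiv), CDI (1.7 equiv), THF, rt, 1 h, N2 purge (acyl imidazole formed in situ); then (5aS,10bR)-aminoindanol-derived N-mesityl triazolium BF4 (15 mol %), Cs2CO3 (1.5 equiv), 4 Å MS, −20 °C; 4 added over 4 h by syringe pump; → 0 °C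
Reagents that add atoms: none (CDI, catalyst and base are not retained)
Why: Proposed new method: base-induced O→O Boc transfer in 4 followed by loss of tert-butyl carbonate generates the dearomatized o-quinone methide (known anionic o-quinone methide generation from O-Boc salicyl alcohols), which is trapped in a formal [4+2] (Michael addition then lactonisation, releasing the carbene) by the chiral NHC-bound (Z)-enolate formed from the acyl imidazole, the closest known reaction type being NHC-catalysed azolium-enolate/o-quinone methide annulation to 3-substituted dihydrocoumarins under fluoride triggering; the indane wall of the catalyst blocks one enolate face so C3 is formed as R, and either equivalent OBoc group can migrate, which desymmetrises the ring.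

Step 5
Reactants: 6, (3R)-5-(Boc-oxy)-7-methoxy-3-prenyl-dihydrocoumarin
Product: 7, (3R)-3-[(2,6-dihydroxy-4-methoxyphenyl)methyl]-6-methylhept-5-en-2-one
Conditions: MeNH(OMe)·HCl (4 equiv), i-PrMgCl (8 equiv), THF, −20 °C, 1 h; then MeMgBr (6 equiv), −20 → 0 °C; sat. NH4Cl
Reagents that add atoms: methylmagnesium bromide, C[Mg]Br (N,O-dimethylhydroxylamine is not retained)
Why: the magnesium amide opens the activated aryl lactone to the Weinreb amide and the excess reagents cleave the remaining aryl carbonate, and the chelated tetrahedral adduct with MeMgBr stops cleanly at the methyl ketone (Weinreb ketone synthesis) without epimerising C3; any 5-OH analogue of 6 converges here.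

Step 6
Reactants: 7, (3R)-keto-resorcinol
Product: 8, (3R)-3-{[4-methoxy-2,6-bis(methoxymethoxy)phenyl]methyl}-6-methylhept-5-en-2-one
Conditions: MOMCl (3 equiv), i-Pr2NEt (4 equiv), n-Bu4NI (10 mol %), CH2Cl2, 0 °C → rt
Reagents that add atoms: chloromethyl methyl ether, COCCl
Why: amine-base acetalisation of the two unchelated phenols is too mild to enolise the α-stereocentre and installs the ortho-directing groups needed for step 10.

Step 7
Reactants: 8, (3R)-bis-MOM methyl ketone
Product: 9, 5-methoxy-1,3-bis(methoxymethoxy)-2-[(2R)-5-methyl-2-(prop-1-en-2-yl)hex-4-en-1-yl]benzene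
Conditions: Cp2TiMe2 (2.5 equiv), toluene/THF, 65 °C, dark
Reagents that add atoms: dimethyltitanocene (CH2 source), C[Ti](C)(C1C=CC=C1)C1C=CC=C1
Why: Petasis methylenation is neither basic nor acidic, so the α-chiral ketone becomes the isopropenyl group without epimerisation, which completes the (R)-lavandulyl chain and removes the epimerisable centre.

Step 8
Reactants: 10, 2,4-dihydroxybenzaldehyde
Product: 11, 2,4-bis(methoxymethoxy)benzaldehyde
Conditions: NaH (2.4 equiv), MOMCl (2.6 equiv), DMF, 0 °C → rt
Reagents that add atoms: chloromethyl methyl ether, COCCl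
Why: full deprotonation overcomes the chelated 2-OH and gives the bis-acetal in a standard Williamson-type O-alkylation.

Step 9
Reactants: 11, 2,4-bis(MOM-oxy)benzaldehyde; 12, diethyl {2-[methoxy(methyl)amino]-2-oxoethyl}phosphonate
Product: 13, (2E)-3-[2,4-bis(methoxymethoxy)phenyl]-N-methoxy-N-methylprop-2-enamide
Conditions: NaH (1.2 equiv), THF, 0 °C → rt
Reagents that add atoms: none beyond 11 and 12
Why: Horner–Wadsworth–Emmons olefination with a stabilised amide phosphonate gives the E-enamide selectively, so the chalcone double bond geometry is fixed here.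

Step 10
Reactants: 9, bis-MOM (R)-lavandulyl arene; 13, B-ring cinnamoyl Weinreb amide
Product: 14, (2E)-3-[2,4-bis(methoxymethoxy)phenyl]-1-{6-methoxy-2,4-bis(methoxymethoxy)-3-[(2R)-5-methyl-2-(prop-1-en-2-yl)hex-4-en-1-yl]phenyl}prop-2-en-1-one
Conditions: n-BuLi (1.15 equiv), TMEDA (1.2 equiv), THF, −10 → 0 °C, 1 h; then 13 (1.2 equiv), −78 → −20 °C; sat. NH4Cl
Reagents that add atoms: none
Why: directed ortho-metalation occurs at the ring C–H flanked by OMOM and OMe (the two such positions give the same compound), and 1,2-addition of the aryllithium to the Weinreb amide gives a stable chelate that releases the E-enone only on quench, so the ketone ends up between an oxygenated carbon and the OMe-bearing carbon as required.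

Step 11
Reactants: 14, tetra-MOM kuraridin
Product: 15, kuraridin
Conditions: 3 M aq. HCl/MeOH (1:5), rt, dark, monitored by HPLC and stopped at full conversion
Reagents that add atoms: none
Why: aryl MOM acetals hydrolyse at rt faster than the lavandulyl alkenes are protonated or the 2'-hydroxychalcone closes to the flavanone (as in MOM removal from prenylated polyhydroxychalcones), and working in the dark avoids E→Z isomerisation of the 2-hydroxychalcone.

**Compound list**
1 | 2,4,6-trihydroxybenzaldehyde | O=Cc1c(O)cc(O)cc1O | starting material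
2 | 2,6-dihydroxy-4-methoxybenzaldehyde | COc1cc(O)c(C=O)c(O)c1 | intermediate
3 | 2,6-bis[(tert-butoxycarbonyl)oxy]-4-methoxybenzaldehyde | COc1cc(OC(=O)OC(C)(C)C)c(C=O)c(OC(=O)OC(C)(C)C)c1 | intermediate
4 | {2,6-bis[(tert-butoxycarbonyl)oxy]-4-methoxyphenyl}methanol | COc1cc(OC(=O)OC(C)(C)C)c(CO)c(OC(=O)OC(C)(C)C)c1 | intermediate
5 | 5-methylhex-4-enoic acid | CC(C)=CCCC(=O)O | starting material
6 | (3R)-5-[(tert-butoxycarbonyl)oxy]-7-methoxy-3-(3-methylbut-2-en-1-yl)-3,4-dihydro-2H-chromen-2-one | CC(C)=CC[C@@H]1Cc2c(OC(=O)OC(C)(C)C)cc(OC)cc2OC1=O | intermediate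
7 | (3R)-3-[(2,6-dihydroxy-4-methoxyphenyl)methyl]-6-methylhept-5-en-2-one | CC(=O)[C@H](CC=C(C)C)Cc1c(O)cc(OC)cc1O | intermediate
8 | (3R)-3-{[4-methoxy-2,6-bis(methoxymethoxy)phenyl]methyl}-6-methylhept-5-en-2-one | CC(=O)[C@H](CC=C(C)C)Cc1c(OCOC)cc(OC)cc1OCOC | intermediate
9 | 5-methoxy-1,3-bis(methoxymethoxy)-2-[(2R)-5-methyl-2-(prop-1-en-2-yl)hex-4-en-1-yl]benzene | C=C(C)[C@H](CC=C(C)C)Cc1c(OCOC)cc(OC)cc1OCOC | intermediate
10 | 2,4-dihydroxybenzaldehyde | O=Cc1ccc(O)cc1O | starting material
11 | 2,4-bis(methoxymethoxy)benzaldehyde | COCOc1ccc(C=O)c(OCOC)c1 | intermediate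
12 | diethyl {2-[methoxy(methyl)amino]-2-oxoethyl}phosphonate | CCOP(=O)(CC(=O)N(C)OC)OCC | starting material
13 | (2E)-3-[2,4-bis(methoxymethoxy)phenyl]-N-methoxy-N-methylprop-2-enamide | CON(C)C(=O)/C=C/c1ccc(OCOC)cc1OCOC | intermediate
14 | (2E)-3-[2,4-bis(methoxymethoxy)phenyl]-1-{6-methoxy-2,4-bis(methoxymethoxy)-3-[(2R)-5-methyl-2-(prop-1-en-2-yl)hex-4-en-1-yl]phenyl}prop-2-en-1-one | C=C(C)[C@H](CC=C(C)C)Cc1c(OCOC)cc(OC)c(C(=O)/C=C/c2ccc(OCOC)cc2OCOC)c1OCOC | intermediate
15 | kuraridin, (2E)-1-{2,4-dihydroxy-6-methoxy-3-[(2R)-5-methyl-2-(prop-1-en-2-yl)hex-4-en-1-yl]phenyl}-3-(2,4-dihydroxyphenyl)prop-2-en-1-one | C=C(C)[C@H](CC=C(C)C)Cc1c(O)cc(OC)c(C(=O)/C=C/c2ccc(O)cc2O)c1O | target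

**Step count**
- Total steps: 11
- Longest linear sequence: 9 (steps 1–7, 10, 11)

**Three steps most likely to fail, with fallbacks**
1. Step 4 (o-quinone methide/NHC-enolate annulation). Risks are o-quinone methide oligomerisation, Boc cleavage by imidazole or tert-butoxide, and modest ee. Fallback: switch to auxiliary control. The sodium enolate of (4S)-4-benzyl-3-(5-methylhex-4-enoyl)oxazolidin-2-one is alkylated with the o-quinone methide generated from 4 by t-BuMgCl at −78 °C (or with 2,6-bis(methoxymethoxy)-4-methoxybenzyl bromide), and the imide is then transaminated to the Weinreb amide to rejoin the route at step 5.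
2. Step 10 (hindered aryllithium plus enamide). Risks are 1,4-addition and competing metalation of the B ring. Fallback: build the enone stepwise. The aryllithium from 9 is quenched with N-methoxy-N-methylacetamide to give the acetophenone, which undergoes Claisen–Schmidt condensation with aldehyde 11 (KOH, EtOH) to give the same compound 14.
3. Step 11 (acidic global deprotection). Risks are chroman formation from the lavandulyl group, flavanone closure to kurarinone, and flavylium formation. Fallback: redesign the protecting-group strategy. 1-Ethoxyethyl ethers (ethyl vinyl ether, PPTS) replace MOM in steps 6 and 8; they direct the lithiation equally well and are removed at the end with PPTS/MeOH at rt.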